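The earlier runs and the new flask were computed for an exercise; scatter was added.

At early times the green flask and the colder teal flask climb together, with L at 23.0 % and 23.8 % of the Q charged after 20.0 h. Green then tops out at a highest reading of 42.9 % at 60.0 h and falls to 34.1 % at 144 h.

| setting | green | teal | flask |
|---|---|---|---|
| Q | 0.48 M | 0.48 M | 0.48 M |
| Z | 0.48 M | 0.48 M | 0.480 M |
| temperature | 0 °C | −5 °C | 0 °C |
| remark | the very flask that is asked about, followed so far | run made earlier |  |
| time |  |  | 6.0 d |

| run | time / h | L / % |
|---|---|---|
| green | 20.0 | 23.0 |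
| green | 40.0 | 39.2 |
| green | 60.0 | 42.9 |
| green | 72.0 | 41.4 |
| green | 96.0 | 37.7 |
| green | 120 | 35.5 |
| green | 144 | 34.1 |
| teal | 20.0 | 23.8 |
| teal | 40.0 | 43.9 |
| teal | 60.0 | 58.1 |
| teal | 72.0 | 60.2 |
| teal | 96.0 | 57.9 |
| teal | 120 | 53.9 |
| teal | 144 | 49.9 |

(scatter of a reading: 0.5 percentage points)

- oak: at 6.0 d add Z, 100 % of the amount charged, then wait 3.0 d
- larch: change nothing and wait 3.0 d more
- elm: at 6.0 d raise the temperature by 10 K, then wait 3.0 d

- the volume of additions can be left aside
- at the start none of Q is in solution
- a reading or a percentage of L counts all its forms, free or not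

- L, in percent of the Q first charged, at 6.0 d
- which option adds most L ("none" when 2 percentage points or less is all one gets) (oak / larch / elm / none)
- L present, in percent of the Q first charged, after oak
- L present, in percent of the Q first charged, after larch

For "now" I take the last green reading, since that is the time asked. Oak is the harder question. I treat Z as the limiting reagent and carry one quantity, read at the end of green: the yield on Z, Y, the points of L held per equivalent of Z charged, 34.1 %.

For a rough floor, an estimate and no proof, I hold the L already there at the last green reading and let the second charge of Z do what the first had done by then, which gives 68.2 %. For a rough ceiling, I let it do what the first did at its highest reading, which gives 77.0 %. The fresh charge has 3.0 d, however, and the green reading at that age is 41.4 %, so the ceiling tightens to 75.5 %. Replacing the range by its mean, I commit to 71.8 %, give or take 3.6 percentage points.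

The forecast says 34.1 % now, 32.6 % after larch, and oak as the best option. For oak it gives 50 %, which is 18 points below my floor, with L climbing “until the remaining Q (about 30–35 %) is used”.

The flask gives 33.5 % now, 32.5 % after larch and 68.3 % after oak, which sits at my floor.

    Q ⇌ E, rate k1*(cs1 - [E]) while solid is left; crystals form when [E] > cs1 (solubility = 0.260 M, k = 4.50 × 10⁻⁴ /min)
    E + Z → L (k = 0.0360 /M/min, Ea = 54.0 kJ/mol)
    G ⇌ L, rate k3*(cs3 - [L]) while solid is left; crystals form when [L] > cs3 (solubility = 0.190 M, k = 0.0270 /min)
    L ⇌ X (K = 0.860, k = 2.20 × 10⁻⁴ /min, Ea = 91.0 kJ/mol, ΔH = −58.0 kJ/mol)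
    Z → D (k = 3.10 × 10⁻⁴ /min, Ea = 92.0 kJ/mol)
    (constants at 0 °C)

Oak is the best option. At 144 h the flask holds solid Q at 0 %, Z at 0 % and E, the dissolved form made from Q, at 39.8 %. Oak's one further equivalent of Z adds 35 points, against a Y of 34.1 %. In the same flask charged with 0.29 M of Z, which is 0.604 equiv, Y gives 20.6 % at 144 h, and that flask stands at 22.6 %.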